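Everything rests on cutting the cyclohexane (ring A) between the tertiary carbinol carbon C1 and the neighbouring ring carbon C6 that bears the exocyclic methylene. A ligand-controlled, nickel-catalysed reductive addition of a 2-bromoalkene to a ketone closes ring A and, in one operation, forms the C1–C6 bond, the hindered carbinol beside the gem-dimethyl carbon C2, and its S configuration. The feature exploited is the direct bond from the carbinol carbon to the methylene-bearing carbon, as an internally metallated alkene would create by attacking a carbonyl. The precursor, 12, is an acyclic bromo ketone: bromoalkene, three methylenes, CMe2, carbonyl, then a two-carbon arm ending in a silyl alkyne, which later supplies the quaternary carbon of the dioxane (ring B).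

Key step: step 7

Remark: the remote carbonyl carbon of 12 and 13 is carried as a C-silyl alkyne (the dehydrated equivalent of the methyl ketone) instead of a ketal; carbon skeleton, bond formed and ring closed are unchanged, the new tertiary alcohol cannot form a cyclic hemiketal, and the alkyne is the handle for the later Z-selective methyl-metalation.

Atom labels used below: ring A C1 (carbinol), C2 (CMe2), C6 (C=CH2); ring B O1, O2, C3 (CH carrying the propanoate), C4, C5, C6 (quaternary); side chain C1 (ester carbon), C2 (CHMe).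

Step 1
Reactants: 1 pent-4-yn-1-ol
Product: 2 4-bromopent-4-en-1-ol
Conditions: Et4NBr, HBr (gas), CH2Cl2, 40 °C
Reagents that add atoms: hydrogen bromide, Br
Why: Markovnikov hydrobromination of the terminal alkyne by the hydrogen dibromide ion places bromine on the internal carbon and leaves the primary alcohol untouched.

Step 2
Reactants: 2 4-bromopent-4-en-1-ol
Product: 3 2-bromo-5-iodopent-1-ene
Conditions: I2, PPh3, imidazole, CH2Cl2, 0 °C to rt
Reagents that add atoms: iodine, II
Why: Appel-type iodination converts the primary alcohol through its oxyphosphonium salt into the iodide by SN2 and does not touch the alkenyl bromide.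

Step 3
Reactants: 4 isobutyronitrile; 3 2-bromo-5-iodopent-1-ene
Product: 6 6-bromo-2,2-dimethylhept-6-enenitrile, via lithiated isobutyronitrile 5 (not isolated)
Conditions: LiN(i-Pr)2, THF, −78 °C; then 3, −78 °C to rt
Reagents that add atoms: none
Why: Alkylation of the α-lithio nitrile with the unhindered primary iodide builds the quaternary carbon, and the alkenyl bromide is inert to this stabilised anion at low temperature.

Step 4
Reactants: 6 6-bromo-2,2-dimethylhept-6-enenitrile
Product: 8 6-bromo-2,2-dimethylhept-6-enal, via aluminium aldimide 7 (not isolated)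
Conditions: i-Bu2AlH, CH2Cl2, −78 to 0 °C; then 1 M aq. HCl, 0 °C
Reagents that add atoms: water, O
Why: Partial hydride reduction of the nitrile stops at the N-aluminio aldimine, which aqueous acid hydrolyses to the non-enolisable aldehyde.

Step 5
Reactants: 8 6-bromo-2,2-dimethylhept-6-enal; 9 (4-bromobut-1-yn-1-yl)trimethylsilane
Product: 11 rac-10-bromo-6,6-dimethyl-1-(trimethylsilyl)undec-10-en-1-yn-5-ol, via Grignard reagent 10 (not isolated)
Conditions: 9, Mg, THF, 35 °C; then 8, 0 °C; then aq. NH4Cl
Reagents that add atoms: none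
Why: Grignard addition to a non-enolisable aldehyde is dependable, the alkylmagnesium reagent does not exchange with the alkenyl bromide, and the racemic carbinol centre is erased in step 6.

Step 6
Reactants: 11 rac-10-bromo-6,6-dimethyl-1-(trimethylsilyl)undec-10-en-1-yn-5-ol
Product: 12 10-bromo-6,6-dimethyl-1-(trimethylsilyl)undec-10-en-1-yn-5-one
Conditions: Dess–Martin periodinane, CH2Cl2, rt
Reagents that add atoms: none
Why: Dess–Martin oxidation gives the hindered ketone under near-neutral conditions that spare the alkenyl bromide and the alkynylsilane.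

Step 7
Reactants: 12 10-bromo-6,6-dimethyl-1-(trimethylsilyl)undec-10-en-1-yn-5-one
Product: 13 (1S)-2,2-dimethyl-6-methylidene-1-[4-(trimethylsilyl)but-3-yn-1-yl]cyclohexan-1-ol
Conditions: NiBr2·glyme (10 mol %), t-Bu-PHOX (12 mol %; one antipode, as fixed in a first run), Mn powder (3 equiv), DMA, 25 °C; then aq. NH4Cl
Reagents that add atoms: none
Why: Proposed new method: zerovalent nickel carrying the chiral P,N ligand inserts into the alkenyl C–Br bond, manganese reduces the resulting alkenylnickel bromide to a more nucleophilic monovalent alkenylnickel, and this adds across the coordinated ketone before the alkoxide passes to divalent manganese and the catalyst is reduced again. The closest known reaction types are the nickel-catalysed reductive cyclisation of aryl and alkenyl halides onto ketones (enantioselective for aryl halide–ketone and desymmetrising diketone cases) and the intramolecular Nozaki–Hiyama–Kishi reaction; enantioface selection at an acyclic α-quaternary dialkyl ketone has not been shown. Ring A closes in the 6-exo-trig mode by attack of C6 on the carbonyl carbon C1. The new stereocentre C1 is controlled by the ligand on nickel alone, since the substrate has no stereocentre; the CMe2 arm is locked in the forming ring, so the ligand only has to tell the carbonyl oxygen from the butynyl arm. The step needs activation of the C–Br bond and 1,2-addition in preference to enolisation, pinacol coupling or protodebromination: the quaternary carbon blocks enolisation on one side, six-membered delivery makes addition fast, and the trimethylsilyl cap keeps nickel off the alkyne. The ligand antipode that gives the S carbinol is to be fixed in a first run with both antipodes against the racemate.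

Step 8
Reactants: 13 (1S)-2,2-dimethyl-6-methylidene-1-[4-(trimethylsilyl)but-3-yn-1-yl]cyclohexan-1-ol
Product: 14 triethyl({(1S)-2,2-dimethyl-6-methylidene-1-[4-(trimethylsilyl)but-3-yn-1-yl]cyclohexyl}oxy)silane
Conditions: Et3SiOTf, 2,6-lutidine, CH2Cl2, 0 °C to rt
Reagents that add atoms: triethylsilyl trifluoromethanesulfonate, CC[Si](CC)(CC)OS(=O)(=O)C(F)(F)F
Why: O-Silylation with the silyl triflate caps the hindered tertiary alcohol so that it can neither consume Lewis acid nor attack an activated alkene later.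

Step 9
Reactants: 14 triethyl({(1S)-2,2-dimethyl-6-methylidene-1-[4-(trimethylsilyl)but-3-yn-1-yl]cyclohexyl}oxy)silane
Product: 15 {[(1S)-1-(but-3-yn-1-yl)-2,2-dimethyl-6-methylidenecyclohexyl]oxy}triethylsilane
Conditions: K2CO3 (cat.), MeOH, rt
Reagents that add atoms: none
Why: Base-catalysed methanolysis (protodesilylation) cleaves the alkynyl C–Si bond, while the hindered tertiary triethylsilyl ether is stable to carbonate.

Step 10
Reactants: 16 methyl (2R)-3-hydroxy-2-methylpropanoate
Product: 17 methyl (2R)-3-[(tert-butyldimethylsilyl)oxy]-2-methylpropanoate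
Conditions: t-BuMe2SiCl, imidazole, CH2Cl2, rt
Reagents that add atoms: tert-butyldimethylsilyl chloride, CC(C)(C)[Si](C)(C)Cl
Why: Imidazole-promoted silylation protects the primary alcohol, which becomes the ester carbon C1 at the end, without affecting the stereocentre.

Step 11
Reactants: 17 methyl (2R)-3-[(tert-butyldimethylsilyl)oxy]-2-methylpropanoate
Product: 19 (2R)-3-[(tert-butyldimethylsilyl)oxy]-2-methylpropanal, via aluminium hemiacetal 18 (not isolated)
Conditions: i-Bu2AlH, CH2Cl2, −78 °C; then H2O, aq. potassium sodium tartrate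
Reagents that add atoms: none
Why: Low-temperature partial reduction holds the tetrahedral aluminium hemiacetal until work-up, so the aldehyde forms without over-reduction or epimerisation of the α-centre.

Step 12
Reactants: 19 (2R)-3-[(tert-butyldimethylsilyl)oxy]-2-methylpropanal
Product: 20 tert-butyldimethyl{[(2S)-2-methylbut-3-en-1-yl]oxy}silane
Conditions: Ph3PCH3Br, KN(SiMe3)2, THF, 0 °C; then 19, −78 °C to rt
Reagents that add atoms: methyltriphenylphosphonium bromide, C[P+](c1ccccc1)(c1ccccc1)c1ccccc1.[Br-]
Why: Wittig methylenation with the non-stabilised ylide at low temperature converts the aldehyde into the terminal alkene faster than the α-centre can epimerise (the descriptor changes only through priority rules).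

Step 13
Reactants: 20 tert-butyldimethyl{[(2S)-2-methylbut-3-en-1-yl]oxy}silane
Product: 21 tert-butyldimethyl{(2R)-2-[(2RS)-oxiran-2-yl]propoxy}silane
Conditions: m-CPBA, CH2Cl2, 0 °C to rt
Reagents that add atoms: 3-chloroperbenzoic acid, OOC(=O)c1cccc(Cl)c1
Why: Prilezhaev epoxidation of the monosubstituted alkene is reliable but should show little facial preference, so both oxirane epimers are expected and are resolved in step 14.

Step 14
Reactants: 21 tert-butyldimethyl{(2R)-2-[(2RS)-oxiran-2-yl]propoxy}silane
Product: 22 tert-butyldimethyl{(2R)-2-[(2S)-oxiran-2-yl]propoxy}silane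
Conditions: (S,S)-(salen)Co(OAc) [salen = N,N′-bis(3,5-di-tert-butylsalicylidene)cyclohexane-1,2-diaminate] (1 mol %), H2O (0.55 equiv), THF, 0 °C to rt
Reagents that add atoms: none
Why: Jacobsen hydrolytic kinetic resolution, in which the (S,S) catalyst hydrolyses the R oxirane of alkyl-substituted epoxides under catalyst control, should leave the S oxirane epimer, which is separated from the polar diol.

Step 15
Reactants: 15 {[(1S)-1-(but-3-yn-1-yl)-2,2-dimethyl-6-methylidenecyclohexyl]oxy}triethylsilane; 22 tert-butyldimethyl{(2R)-2-[(2S)-oxiran-2-yl]propoxy}silane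
Product: 24 (2R,3R)-1-[(tert-butyldimethylsilyl)oxy]-8-[(1S)-2,2-dimethyl-6-methylidene-1-(triethylsilyloxy)cyclohexyl]-2-methyloct-5-yn-3-ol, via lithium acetylide 23 (not isolated)
Conditions: n-BuLi, THF, −78 °C; BF3·OEt2; then 22, −78 °C; then aq. NH4Cl
Reagents that add atoms: none
Why: Yamaguchi–Hirao alkynylation opens the BF3-activated epoxide at its CH2 carbon, so the oxirane stereocentre is carried over untouched as the C3 carbinol (R) next to the C2 methyl centre.

Step 16
Reactants: 24 (2R,3R)-1-[(tert-butyldimethylsilyl)oxy]-8-[(1S)-2,2-dimethyl-6-methylidene-1-(triethylsilyloxy)cyclohexyl]-2-methyloct-5-yn-3-ol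
Product: 26 (2R,3R,5Z)-1-[(tert-butyldimethylsilyl)oxy]-8-[(1S)-2,2-dimethyl-6-methylidene-1-(triethylsilyloxy)cyclohexyl]-2,6-dimethyloct-5-en-3-ol, via alkenylmagnesium bromide 25 (not isolated)
Conditions: Fe(acac)3 (20 mol %), MeMgBr (5 equiv), THF, −78 to 0 °C; then aq. NH4Cl
Reagents that add atoms: methylmagnesium bromide, C[Mg]Br
Why: Alkoxide-directed iron-catalysed syn-carbomagnesiation of the homopropargylic alcohol delivers methyl to the distal alkyne carbon (C6) and magnesium to the proximal one (C5), and protonation with retention gives the Z alkene with the long chain cis to C4.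

Step 17
Reactants: 26 (2R,3R,5Z)-1-[(tert-butyldimethylsilyl)oxy]-8-[(1S)-2,2-dimethyl-6-methylidene-1-(triethylsilyloxy)cyclohexyl]-2,6-dimethyloct-5-en-3-ol
Product: 27 (2R,3R,5Z)-1-[(tert-butyldimethylsilyl)oxy]-8-[(1S)-2,2-dimethyl-6-methylidene-1-(triethylsilyloxy)cyclohexyl]-2,6-dimethyloct-5-en-3-yl methanesulfonate
Conditions: MsCl, Et3N, CH2Cl2, 0 °C
Reagents that add atoms: methanesulfonyl chloride, CS(=O)(=O)Cl
Why: Sulfonylation of the secondary alcohol proceeds with retention at C3 and turns the hydroxyl into a leaving group.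

Step 18
Reactants: 27 (2R,3R,5Z)-1-[(tert-butyldimethylsilyl)oxy]-8-[(1S)-2,2-dimethyl-6-methylidene-1-(triethylsilyloxy)cyclohexyl]-2,6-dimethyloct-5-en-3-yl methanesulfonate
Product: 28 tert-butyl{[(2R,3S,5Z)-8-[(1S)-2,2-dimethyl-6-methylidene-1-(triethylsilyloxy)cyclohexyl]-3-hydroperoxy-2,6-dimethyloct-5-en-1-yl]oxy}dimethylsilane
Conditions: 50% aq. H2O2 (large excess), KOH, MeOH–THF, 0 °C to rt
Reagents that add atoms: hydrogen peroxide, OO
Why: SN2 perhydrolysis of the secondary sulfonate by the hydroperoxide anion, a strong α-effect nucleophile but a weak base, inverts C3 to the S configuration required in ring B.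

Step 19
Reactants: 28 tert-butyl{[(2R,3S,5Z)-8-[(1S)-2,2-dimethyl-6-methylidene-1-(triethylsilyloxy)cyclohexyl]-3-hydroperoxy-2,6-dimethyloct-5-en-1-yl]oxy}dimethylsilane
Product: 30 tert-butyl{(2R)-2-[(3S,6R)-6-{2-[(1S)-2,2-dimethyl-6-methylidene-1-(triethylsilyloxy)cyclohexyl]ethyl}-6-methyl-1,2-dioxan-3-yl]propoxy}dimethylsilane, via acetoxymercurio dioxane 29 (not isolated)
Conditions: Hg(OAc)2 (1.05 equiv), CH2Cl2, 0 °C; then NaBH4, aq. NaOH, 0 °C
Reagents that add atoms: none
Why: Cycloperoxymercuration, in which the hydroperoxide opens the mercurinium ion of the trisubstituted alkene at the tertiary carbon C6 (Markovnikov, 6-endo, anti to mercury) through a chair with the C3 substituent equatorial, should with the Z alkene place the long chain axial and the methyl equatorial at C6 (6R, favoured kinetically and, if mercuration reverses, thermodynamically), the ring A methylene and the silylated oxygen offering no free nucleophile to trap their mercurinium ion, before alkaline borohydride replaces mercury at C5 by hydrogen.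

Step 20
Reactants: 30 tert-butyl{(2R)-2-[(3S,6R)-6-{2-[(1S)-2,2-dimethyl-6-methylidene-1-(triethylsilyloxy)cyclohexyl]ethyl}-6-methyl-1,2-dioxan-3-yl]propoxy}dimethylsilane
Product: 31 (2R)-2-[(3S,6R)-6-{2-[(1S)-1-hydroxy-2,2-dimethyl-6-methylidenecyclohexyl]ethyl}-6-methyl-1,2-dioxan-3-yl]propan-1-ol
Conditions: HF·pyridine, pyridine, THF, 0 °C to rt
Reagents that add atoms: none
Why: Fluoride-mediated desilylation removes both silyl ethers, and the pyridine buffer protects the peroxide and the tertiary allylic alcohol from acid.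

Step 21
Reactants: 31 (2R)-2-[(3S,6R)-6-{2-[(1S)-1-hydroxy-2,2-dimethyl-6-methylidenecyclohexyl]ethyl}-6-methyl-1,2-dioxan-3-yl]propan-1-ol
Product: 32 (2S)-2-[(3S,6R)-6-{2-[(1S)-1-hydroxy-2,2-dimethyl-6-methylidenecyclohexyl]ethyl}-6-methyl-1,2-dioxan-3-yl]propanoic acid
Conditions: TEMPO (cat.), PhI(OAc)2, MeCN–H2O, rt
Reagents that add atoms: water, O
Why: Oxoammonium-catalysed oxidation takes only the primary alcohol, through the aldehyde hydrate, to the acid under near-neutral conditions that leave the tertiary alcohol, the alkene, the peroxide and the C2 configuration alone.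

Step 22
Reactants: 32 (2S)-2-[(3S,6R)-6-{2-[(1S)-1-hydroxy-2,2-dimethyl-6-methylidenecyclohexyl]ethyl}-6-methyl-1,2-dioxan-3-yl]propanoic acid
Product: 33 methyl (2S)-2-[(3S,6R)-6-{2-[(1S)-1-hydroxy-2,2-dimethyl-6-methylidenecyclohexyl]ethyl}-6-methyl-1,2-dioxan-3-yl]propanoate
Conditions: Me3SiCHN2, MeOH–toluene, 0 °C
Reagents that add atoms: (trimethylsilyl)diazomethane, C[Si](C)(C)C=[N+]=[N-]
Why: O-Methylation of the carboxylic acid by the diazoalkane is neutral and selective for the acid, so the tertiary alcohol and the peroxide survive and the target results.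

Compound list
1 | pent-4-yn-1-ol | C#CCCCO | starting material
2 | 4-bromopent-4-en-1-ol | C=C(Br)CCCO | intermediate
3 | 2-bromo-5-iodopent-1-ene | C=C(Br)CCCI | intermediate
4 | isobutyronitrile | CC(C)C#N | starting material
5 | 2-lithio-2-methylpropanenitrile (not isolated) | [Li]C(C)(C)C#N | intermediate
6 | 6-bromo-2,2-dimethylhept-6-enenitrile | C=C(Br)CCCC(C)(C)C#N | intermediate
7 | N-(diisobutylalumanyl)-6-bromo-2,2-dimethylhept-6-en-1-imine (not isolated) | C=C(Br)CCCC(C)(C)C=N[Al](CC(C)C)CC(C)C | intermediate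
8 | 6-bromo-2,2-dimethylhept-6-enal | C=C(Br)CCCC(C)(C)C=O | intermediate
9 | (4-bromobut-1-yn-1-yl)trimethylsilane | C[Si](C)(C)C#CCCBr | starting material
10 | [4-(trimethylsilyl)but-3-yn-1-yl]magnesium bromide (not isolated) | C[Si](C)(C)C#CCC[Mg]Br | intermediate
11 | rac-10-bromo-6,6-dimethyl-1-(trimethylsilyl)undec-10-en-1-yn-5-ol | C=C(Br)CCCC(C)(C)C(O)CCC#C[Si](C)(C)C | intermediate
12 | 10-bromo-6,6-dimethyl-1-(trimethylsilyl)undec-10-en-1-yn-5-one | C=C(Br)CCCC(C)(C)C(=O)CCC#C[Si](C)(C)C | intermediate
13 | (1S)-2,2-dimethyl-6-methylidene-1-[4-(trimethylsilyl)but-3-yn-1-yl]cyclohexan-1-ol | C=C1CCCC(C)(C)[C@@]1(O)CCC#C[Si](C)(C)C | intermediate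
14 | triethyl({(1S)-2,2-dimethyl-6-methylidene-1-[4-(trimethylsilyl)but-3-yn-1-yl]cyclohexyl}oxy)silane | C=C1CCCC(C)(C)[C@@]1(O[Si](CC)(CC)CC)CCC#C[Si](C)(C)C | intermediate
15 | {[(1S)-1-(but-3-yn-1-yl)-2,2-dimethyl-6-methylidenecyclohexyl]oxy}triethylsilane | C=C1CCCC(C)(C)[C@@]1(O[Si](CC)(CC)CC)CCC#C | intermediate
16 | methyl (2R)-3-hydroxy-2-methylpropanoate | COC(=O)[C@H](C)CO | starting material
17 | methyl (2R)-3-[(tert-butyldimethylsilyl)oxy]-2-methylpropanoate | COC(=O)[C@H](C)CO[Si](C)(C)C(C)(C)C | intermediate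
18 | diisobutylaluminium hemiacetal of 17 (not isolated; hemiacetal carbon undefined) | COC(O[Al](CC(C)C)CC(C)C)[C@H](C)CO[Si](C)(C)C(C)(C)C | intermediate
19 | (2R)-3-[(tert-butyldimethylsilyl)oxy]-2-methylpropanal | O=C[C@H](C)CO[Si](C)(C)C(C)(C)C | intermediate
20 | tert-butyldimethyl{[(2S)-2-methylbut-3-en-1-yl]oxy}silane | C=C[C@H](C)CO[Si](C)(C)C(C)(C)C | intermediate
21 | tert-butyldimethyl{(2R)-2-[(2RS)-oxiran-2-yl]propoxy}silane (both oxirane epimers) | C1OC1[C@H](C)CO[Si](C)(C)C(C)(C)C | intermediate
22 | tert-butyldimethyl{(2R)-2-[(2S)-oxiran-2-yl]propoxy}silane | C1O[C@H]1[C@H](C)CO[Si](C)(C)C(C)(C)C | intermediate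
23 | lithium acetylide of 15 (not isolated) | C=C1CCCC(C)(C)[C@@]1(O[Si](CC)(CC)CC)CCC#C[Li] | intermediate
24 | (2R,3R)-1-[(tert-butyldimethylsilyl)oxy]-8-[(1S)-2,2-dimethyl-6-methylidene-1-(triethylsilyloxy)cyclohexyl]-2-methyloct-5-yn-3-ol | C=C1CCCC(C)(C)[C@@]1(O[Si](CC)(CC)CC)CCC#CC[C@@H](O)[C@H](C)CO[Si](C)(C)C(C)(C)C | intermediate
25 | bromomagnesium alkoxide of the (5E)-5-(bromomagnesio)alkene from 24 (not isolated) | C=C1CCCC(C)(C)[C@@]1(O[Si](CC)(CC)CC)CC/C(C)=C(/[Mg]Br)C[C@@H](O[Mg]Br)[C@H](C)CO[Si](C)(C)C(C)(C)C | intermediate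
26 | (2R,3R,5Z)-1-[(tert-butyldimethylsilyl)oxy]-8-[(1S)-2,2-dimethyl-6-methylidene-1-(triethylsilyloxy)cyclohexyl]-2,6-dimethyloct-5-en-3-ol | C=C1CCCC(C)(C)[C@@]1(O[Si](CC)(CC)CC)CC/C(C)=C\C[C@@H](O)[C@H](C)CO[Si](C)(C)C(C)(C)C | intermediate
27 | (2R,3R,5Z)-1-[(tert-butyldimethylsilyl)oxy]-8-[(1S)-2,2-dimethyl-6-methylidene-1-(triethylsilyloxy)cyclohexyl]-2,6-dimethyloct-5-en-3-yl methanesulfonate | C=C1CCCC(C)(C)[C@@]1(O[Si](CC)(CC)CC)CC/C(C)=C\C[C@@H](OS(C)(=O)=O)[C@H](C)CO[Si](C)(C)C(C)(C)C | intermediate
28 | tert-butyl{[(2R,3S,5Z)-8-[(1S)-2,2-dimethyl-6-methylidene-1-(triethylsilyloxy)cyclohexyl]-3-hydroperoxy-2,6-dimethyloct-5-en-1-yl]oxy}dimethylsilane | C=C1CCCC(C)(C)[C@@]1(O[Si](CC)(CC)CC)CC/C(C)=C\C[C@H](OO)[C@H](C)CO[Si](C)(C)C(C)(C)C | intermediate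
29 | 5-(acetoxymercurio) derivative of 30, (3S,5S,6S) in ring B, mercury equatorial and anti to O1 (not isolated) | C=C1CCCC(C)(C)[C@@]1(O[Si](CC)(CC)CC)CC[C@@]1(C)[C@@H]([Hg]OC(C)=O)C[C@@H]([C@H](C)CO[Si](C)(C)C(C)(C)C)OO1 | intermediate
30 | tert-butyl{(2R)-2-[(3S,6R)-6-{2-[(1S)-2,2-dimethyl-6-methylidene-1-(triethylsilyloxy)cyclohexyl]ethyl}-6-methyl-1,2-dioxan-3-yl]propoxy}dimethylsilane | C=C1CCCC(C)(C)[C@@]1(O[Si](CC)(CC)CC)CC[C@@]1(C)CC[C@@H]([C@H](C)CO[Si](C)(C)C(C)(C)C)OO1 | intermediate
31 | (2R)-2-[(3S,6R)-6-{2-[(1S)-1-hydroxy-2,2-dimethyl-6-methylidenecyclohexyl]ethyl}-6-methyl-1,2-dioxan-3-yl]propan-1-ol | C=C1CCCC(C)(C)[C@@]1(O)CC[C@@]1(C)CC[C@@H]([C@H](C)CO)OO1 | intermediate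
32 | (2S)-2-[(3S,6R)-6-{2-[(1S)-1-hydroxy-2,2-dimethyl-6-methylidenecyclohexyl]ethyl}-6-methyl-1,2-dioxan-3-yl]propanoic acid | C=C1CCCC(C)(C)[C@@]1(O)CC[C@@]1(C)CC[C@@H]([C@H](C)C(=O)O)OO1 | intermediate
33 | methyl (2S)-2-[(3S,6R)-6-{2-[(1S)-1-hydroxy-2,2-dimethyl-6-methylidenecyclohexyl]ethyl}-6-methyl-1,2-dioxan-3-yl]propanoate | C=C1CCCC(C)(C)[C@@]1(O)CC[C@@]1(C)CC[C@@H]([C@H](C)C(=O)OC)OO1 | target

Total step count: 22. Longest linear sequence: 17 steps (steps 1–9 and 15–22); steps 10–14 are the side branch to epoxide 22.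

Steps most likely to fail

1. Step 7 (the one step beyond established scope). The ligand may discriminate the two carbonyl faces poorly, or protodebromination may outrun the slow insertion into the hindered ketone. The fallback uses known chemistry and sets out from 12. A stoichiometric Nozaki–Hiyama–Kishi cyclisation (CrCl2, 4 equiv; NiCl2, 2 mol %; DMF, rt) should give the racemic carbinol F1. Its enantiomers are then separated by preparative supercritical-fluid chromatography on a polysaccharide chiral stationary phase. The S enantiomer is 13, where the route resumes at step 8.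

2. Step 18. Elimination of methanesulfonic acid toward C4, which gives a conjugated diene, may outrun the slow bimolecular substitution at the β-branched secondary carbon. The fallback makes the C3–O bond in the ring closure instead and sets out from 27. Mukaiyama–Isayama hydroperoxysilylation (Co(thd)2 cat., thd = 2,2,6,6-tetramethylheptane-3,5-dionate; O2; Et3SiH; ClCH2CH2Cl; rt) is stopped before the hindered ring A methylene reacts. It should add the silylperoxy group at the tertiary carbon of the trisubstituted alkene and give the tertiary triethylsilyl peroxide F2 as both C6 epimers. Bu4NF (1.1 equiv, THF, 0 °C) then frees the peroxide anion, which closes ring B by intramolecular 6-exo-tet SN2 at C3 with inversion. This gives 30 together with its C6 epimer F3, which is removed by chromatography. The route resumes at 30 (step 20); control of C6 is lost in this variant.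

3. Step 19. The mercury electrophile may attack the ring A methylene, or the peroxide may fragment to an epoxy alcohol during hydride demercuration. The fallback sets out from 28. Iodonium-induced cyclisation with N-iodosuccinimide (CH2Cl2, 0 °C, dark) should follow the same anti, 6-endo, Markovnikov course and give the 5-iodo dioxane F4. Radical hydrodeiodination (n-Bu3SnH at high concentration, Et3B–air, toluene, −20 °C) then gives 30, where the route resumes at step 20.

Further compounds
F1 | step 7 | racemic 2,2-dimethyl-6-methylidene-1-[4-(trimethylsilyl)but-3-yn-1-yl]cyclohexan-1-ol | C=C1CCCC(C)(C)C1(O)CCC#C[Si](C)(C)C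
F2 | step 18 | (2R,3R)-1-[(tert-butyldimethylsilyl)oxy]-8-[(1S)-2,2-dimethyl-6-methylidene-1-(triethylsilyloxy)cyclohexyl]-2,6-dimethyl-6-(triethylsilylperoxy)octan-3-yl methanesulfonate (both C6 epimers) | C=C1CCCC(C)(C)[C@@]1(O[Si](CC)(CC)CC)CCC(C)(OO[Si](CC)(CC)CC)CC[C@@H](OS(C)(=O)=O)[C@H](C)CO[Si](C)(C)C(C)(C)C
F3 | step 18 | (3S,6S) epimer of 30 in ring B | C=C1CCCC(C)(C)[C@@]1(O[Si](CC)(CC)CC)CC[C@]1(C)CC[C@@H]([C@H](C)CO[Si](C)(C)C(C)(C)C)OO1
F4 | step 19 | 5-iodo derivative of 30 (iodine equatorial and anti to O1) | C=C1CCCC(C)(C)[C@@]1(O[Si](CC)(CC)CC)CC[C@@]1(C)[C@@H](I)C[C@@H]([C@H](C)CO[Si](C)(C)C(C)(C)C)OO1
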